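**Assumption:** the C3 hemiketal configuration is fixed by the bridged 11-oxabicyclo[6.2.1] framework, so only C6, C7, C8 and C10 need to be set. The ring alkene C4=C5 is Z (C3 cis to C6), as drawn in the target.

## Retrosynthetic overview
- The angelate and C15 silyl ether come off last. The C3 hemiketal comes from MnO2 oxidation of the C3 allylic alcohol, followed by transannular closure onto the C10 tertiary OH.
- The 10-membered carbocycle, the trans-fused lactone and the α-methylene group form together in one SmI2 ketyl–butenolide cyclisation (C7–C8 bond, acetate loss). This cyclisation joins a C8 aldehyde to a γ-alkenyl butenolide.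
- The cyclisation precursor comes from an NHK coupling (C3–C4) of two fragments of comparable size. One is the Z-vinyl iodide butenolide W (from butynediol: CBS reduction, RCM). The other is the C10-stereodefined aldehyde E′ (from 2-butynol: Sharpless AE, then Red-Al).
- Ring order: butenolide (RCM) → 10-membered carbocycle and saturated-to-methylene lactone (SmI2) → bridging THF hemiketal (oxidation).

## Route

**Step 1**
Reactants: 1 but-2-yne-1,4-diol
Product: 2 4-(TBDPSO)but-2-yn-1-ol
Conditions: NaH (0.95 equiv), TBDPSCl, THF, 0 °C → rt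
Reagents that add atoms: TBDPSCl, CC(C)(C)[Si](Cl)(c1ccccc1)c1ccccc1
Why: Limiting alkoxide gives statistical mono-silylation of the symmetric diol (silyl protection).

**Step 2**
Reactants: 2
Product: 3 (Z)-4-(TBDPSO)-3-iodobut-2-en-1-ol
Conditions: Red-Al, Et2O, 0 °C → rt; EtOAc; I2, −78 → 0 °C
Reagents that add atoms: iodine, II
Why: Alkoxide-directed trans-hydroalumination through a five-membered aluminacycle puts Al on C3 cis to CH2O; iodinolysis gives the Z-vinyl iodide (hydroalumination/iodination). This fixes the C3/C6 cis relationship of the ring alkene.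

**Step 3**
Reactants: 3
Product: 4 (Z)-4-(TBDPSO)-3-iodobut-2-enal
Conditions: MnO2 (activated), CH2Cl2, rt
Reagents that add atoms: none
Why: MnO2 oxidises the allylic alcohol selectively and leaves the Z-alkene intact.

**Step 4**
Reactants: 4
Product: 5 (Z)-6-(TBDPSO)-5-iodohexa-1,4-dien-3-ol (racemic)
Conditions: vinylMgBr, THF, −78 °C
Reagents that add atoms: vinylmagnesium bromide, C=C[Mg]Br
Why: 1,2-Grignard addition to the enal; the carbinol is racemic and is reset in steps 5–6.

**Step 5**
Reactants: 5
Product: 6 (Z)-6-(TBDPSO)-5-iodohexa-1,4-dien-3-one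
Conditions: Dess–Martin periodinane, NaHCO3, CH2Cl2, 0 °C
Reagents that add atoms: none
Why: Oxidation of the secondary alcohol to the prochiral ketone.

**Step 6**
Reactants: 6
Product: 7 (3S,4Z)-6-(TBDPSO)-5-iodohexa-1,4-dien-3-ol
Conditions: (R)-Me-CBS (0.1 equiv), BH3·SMe2, THF, −78 °C
Reagents that add atoms: none (hydride only)
Why: Corey–Bakshi–Shibata reduction delivers hydride to one face, differentiating the large Z-iodoalkenyl group from vinyl; this sets the future C6 centre (S in this series, R in the target because CIP priorities switch).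

**Step 7**
Reactants: 8 2-(bromomethyl)acrylic acid
Product: 9 2-(acetoxymethyl)acrylic acid
Conditions: KOAc, DMF, rt; then 1 M HCl
Reagents that add atoms: potassium acetate, CC(=O)[O-].[K+]
Why: SN2 displacement of the allylic bromide by acetate provides the leaving group needed for the later E1cB step.

**Step 8**
Reactants: 7, 9
Product: 10 (3S,4Z)-6-(TBDPSO)-5-iodohexa-1,4-dien-3-yl 2-(acetoxymethyl)acrylate
Conditions: EDC·HCl, DMAP, CH2Cl2, 0 °C
Reagents that add atoms: none
Why: Steglich esterification with retention at the carbinol carbon.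

**Step 9**
Reactants: 10
Product: 11 (5S)-3-(acetoxymethyl)-5-[(Z)-2-iodo-3-(TBDPSO)prop-1-enyl]furan-2(5H)-one (fragment W)
Conditions: Grubbs II (5 mol%), CH2Cl2 (5 mM), 40 °C
Reagents that add atoms: none (ethylene lost)
Why: Ring-closing metathesis of the acrylate with the vinyl group gives the α-substituted butenolide; the hindered trisubstituted vinyl iodide is untouched and the γ-stereocentre is retained.

**Step 10**
Reactants: 12 but-2-yn-1-ol
Product: 13 (Z)-3-iodobut-2-en-1-ol
Conditions: Red-Al, Et2O, 0 °C → rt; EtOAc; I2, −78 °C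
Reagents that add atoms: iodine, II
Why: The same directed hydroalumination/iodination as step 2 gives the Z-iodide with I cis to CH2OH.

**Step 11**
Reactants: 13
Product: 14 (Z)-3-methylhexa-2,5-dien-1-ol
Conditions: allylzinc bromide (2.5 equiv), Pd(PPh3)4 (5 mol%), THF, 0 °C → rt
Reagents that add atoms: allylzinc bromide, C=CC[Zn]Br
Why: Negishi coupling replaces iodine with allyl and keeps the alkene geometry (allyl cis to CH2OH).

**Step 12**
Reactants: 14
Product: 15 (2R,3S)-(3-allyl-3-methyloxiran-2-yl)methanol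
Conditions: Ti(OiPr)4 (0.1 equiv), D-(−)-DET (0.12 equiv), TBHP, 3 Å MS, CH2Cl2, −20 °C
Reagents that add atoms: tert-butyl hydroperoxide, CC(C)(C)OO (supplies O)
Why: Sharpless asymmetric epoxidation; D-(−)-tartrate on the Z-allylic alcohol gives the (2R,3S) epoxide, which sets the quaternary centre that becomes C10 (S).

**Step 13**
Reactants: 15
Product: 16 (S)-3-methylhex-5-ene-1,3-diol
Conditions: Red-Al (3 equiv), THF, 0 °C, 3 h
Reagents that add atoms: none (hydride only)
Why: Directed C2-selective hydride opening of the 2,3-epoxy alcohol (Finan–Kishi reduction) leaves the tertiary OH at C10 with its configuration unchanged.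

**Step 14**
Reactants: 16
Product: 17 (S)-1-(TBSO)-3-methylhex-5-en-3-ol
Conditions: TBSCl, imidazole, CH2Cl2, 0 °C
Reagents that add atoms: TBSCl, C[Si](C)(C(C)(C)C)Cl
Why: The primary OH is silylated selectively over the tertiary OH.

**Step 15**
Reactants: 17
Product: 18 (S)-6-(TBSO)-4-methylhexane-1,4-diol
Conditions: 9-BBN, THF, 0 °C → rt; then NaOH, H2O2
Reagents that add atoms: hydrogen peroxide, OO (supplies O)
Why: Anti-Markovnikov hydroboration–oxidation of the terminal alkene gives the primary alcohol (C3).

**Step 16**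
Reactants: 18
Product: 19 (S)-6-(TBSO)-4-hydroxy-4-methylhexanal (fragment E′; partly the cyclic lactol)
Conditions: TEMPO (0.1 equiv), PhI(OAc)2, CH2Cl2, rt
Reagents that add atoms: none
Why: TEMPO/BAIB oxidises the primary alcohol selectively; the tertiary OH is untouched.

**Step 17**
Reactants: 11, 19
Product: 20 (C3-epimeric allylic alcohol)
Conditions: CrCl2 (10 equiv), NiCl2 (0.02 equiv), DMSO, rt, dark
Reagents that add atoms: none
Why: Nozaki–Hiyama–Kishi coupling of the Z-vinyl iodide with the aldehyde forms the C3–C4 bond with retention of the Z-alkene; the new C3 centre is a 1:1 mixture that is removed by oxidation in step 21.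

**Step 18**
Reactants: 20
Product: 21 (C8 primary alcohol)
Conditions: HF·pyridine, pyridine, THF, 0 °C → rt
Reagents that add atoms: none (H only)
Why: Buffered fluoride removes the primary TBS ether; the more robust TBDPS ether, the acetate and the alcohols survive.

**Step 19**
Reactants: 21
Product: 22 (C8 aldehyde)
Conditions: TEMPO (0.1 equiv), PhI(OAc)2 (1.1 equiv), CH2Cl2, 0 °C
Reagents that add atoms: none
Why: TEMPO oxidation of the primary alcohol is selective over the secondary allylic C3–OH and the tertiary C10–OH.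

**Step 20**
Reactants: 22
Product: 23 (10-membered carbocycle, trans-fused α-methylene-γ-lactone, triol)
Conditions: SmI2 (4.5 equiv), t-BuOH (2 equiv), THF, 0 °C; substrate at 2 mM by syringe pump over 4 h
Reagents that add atoms: none
Why: SmI2 ketyl–olefin cyclisation: the C8 ketyl adds to C7 of the butenolide anti to the C6 substituent (trans lactone, C7 set), Sm(III) chelation to the C10 oxygen is expected to set C8, and the Sm enolate expels acetate by E1cB to give the α-methylene group.

**Step 21**
Reactants: 23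
Product: 24 (bridged hemiketal, C8-OH, C15-OTBDPS)
Conditions: MnO2 (20 equiv), CH2Cl2, rt
Reagents that add atoms: none
Why: MnO2 oxidises the C3 allylic alcohol (C15 is silylated, C8 is not allylic) to the Z-enone, which closes transannularly with the C10 OH. The C3 configuration is dictated by the bridged oxabicycle, and the C3 epimers converge.

**Step 22**
Reactants: 24, 25 angelic acid
Product: 26 (C8 angelate)
Conditions: 25, 2,4,6-trichlorobenzoyl chloride, Et3N, THF; then 24, DMAP, toluene, rt
Reagents that add atoms: none (the acyl group comes from 25)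
Why: Yamaguchi esterification of the secondary C8–OH; the tertiary hemiketal OH is too hindered to compete, and Z-geometry is kept under these mild conditions.

**Step 23**
Reactants: 26
Product: 27 niveusin B
Conditions: HF·pyridine, pyridine, THF, rt, 24 h
Reagents that add atoms: none (H only)
Why: Fluoride removal of the TBDPS ether frees C15–OH; the angelate, lactone and hemiketal are stable to buffered HF.

## Compound list
1 | but-2-yne-1,4-diol | OCC#CCO | starting material
2 | 4-(TBDPSO)but-2-yn-1-ol | OCC#CCO[Si](c1ccccc1)(c1ccccc1)C(C)(C)C | intermediate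
3 | (Z)-4-(TBDPSO)-3-iodobut-2-en-1-ol | OC/C=C(\I)CO[Si](c1ccccc1)(c1ccccc1)C(C)(C)C | intermediate
4 | (Z)-4-(TBDPSO)-3-iodobut-2-enal | O=C/C=C(\I)CO[Si](c1ccccc1)(c1ccccc1)C(C)(C)C | intermediate
5 | (Z)-6-(TBDPSO)-5-iodohexa-1,4-dien-3-ol (racemic) | C=CC(O)/C=C(\I)CO[Si](c1ccccc1)(c1ccccc1)C(C)(C)C | intermediate
6 | (Z)-6-(TBDPSO)-5-iodohexa-1,4-dien-3-one | C=CC(=O)/C=C(\I)CO[Si](c1ccccc1)(c1ccccc1)C(C)(C)C | intermediate
7 | (3S,4Z)-6-(TBDPSO)-5-iodohexa-1,4-dien-3-ol | C=C[C@H](O)/C=C(\I)CO[Si](c1ccccc1)(c1ccccc1)C(C)(C)C | intermediate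
8 | 2-(bromomethyl)acrylic acid | C=C(CBr)C(=O)O | starting material
9 | 2-(acetoxymethyl)acrylic acid | C=C(COC(C)=O)C(=O)O | intermediate
10 | acrylate ester of 7 | C=C[C@H](OC(=O)C(=C)COC(C)=O)/C=C(\I)CO[Si](c1ccccc1)(c1ccccc1)C(C)(C)C | intermediate
11 | (5S)-3-(acetoxymethyl)-5-[(Z)-2-iodo-3-(TBDPSO)prop-1-enyl]furan-2(5H)-one (W) | CC(=O)OCC1=C[C@@H](/C=C(\I)CO[Si](c2ccccc2)(c2ccccc2)C(C)(C)C)OC1=O | intermediate
12 | but-2-yn-1-ol | CC#CCO | starting material
13 | (Z)-3-iodobut-2-en-1-ol | OC/C=C(\I)C | intermediate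
14 | (Z)-3-methylhexa-2,5-dien-1-ol | OC/C=C(\CC=C)C | intermediate
15 | (2R,3S)-(3-allyl-3-methyloxiran-2-yl)methanol | OC[C@H]1O[C@@]1(C)CC=C | intermediate
16 | (S)-3-methylhex-5-ene-1,3-diol | OCC[C@@](C)(O)CC=C | intermediate
17 | (S)-1-(TBSO)-3-methylhex-5-en-3-ol | CC(C)(C)[Si](C)(C)OCC[C@@](C)(O)CC=C | intermediate
18 | (S)-6-(TBSO)-4-methylhexane-1,4-diol | CC(C)(C)[Si](C)(C)OCC[C@@](C)(O)CCCO | intermediate
19 | (S)-6-(TBSO)-4-hydroxy-4-methylhexanal (E′) | CC(C)(C)[Si](C)(C)OCC[C@@](C)(O)CCC=O | intermediate
20 | NHK adduct (C3 epimer mixture) | CC(=O)OCC1=C[C@@H](/C=C(\C(O)CC[C@](C)(O)CCO[Si](C)(C)C(C)(C)C)CO[Si](c2ccccc2)(c2ccccc2)C(C)(C)C)OC1=O | intermediate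
21 | C8 primary alcohol | CC(=O)OCC1=C[C@@H](/C=C(\C(O)CC[C@](C)(O)CCO)CO[Si](c2ccccc2)(c2ccccc2)C(C)(C)C)OC1=O | intermediate
22 | C8 aldehyde | CC(=O)OCC1=C[C@@H](/C=C(\C(O)CC[C@](C)(O)CC=O)CO[Si](c2ccccc2)(c2ccccc2)C(C)(C)C)OC1=O | intermediate
23 | macrocyclic triol lactone | C=C1C(=O)O[C@@H]2/C=C(/CO[Si](c3ccccc3)(c3ccccc3)C(C)(C)C)C(O)CC[C@](C)(O)C[C@@H](O)[C@@H]12 | intermediate
24 | bridged hemiketal, C8-OH, C15-OTBDPS | C=C1C(=O)O[C@@H]2/C=C(/CO[Si](c4ccccc4)(c4ccccc4)C(C)(C)C)[C@@]3(O)CC[C@@](C)(C[C@@H](O)[C@@H]12)O3 | intermediate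
25 | angelic acid ((Z)-2-methylbut-2-enoic acid) | OC(=O)/C(C)=C\C | starting material
26 | C8 angelate, C15-OTBDPS | C=C1C(=O)O[C@@H]2/C=C(/CO[Si](c4ccccc4)(c4ccccc4)C(C)(C)C)[C@@]3(O)CC[C@@](C)(C[C@@H](OC(=O)/C(C)=C\C)[C@@H]12)O3 | intermediate
27 | niveusin B | C=C1C(=O)O[C@@H]2/C=C(/CO)[C@@]3(O)CC[C@@](C)(C[C@@H](OC(=O)/C(C)=C\C)[C@@H]12)O3 | target

## Step count
- Total steps: 23.
- Longest linear sequence: 15 (steps 1–6, 8, 9, 17–23).

## Three steps most likely to fail
1. **Step 20 (SmI2 macrocyclisation).** The 10-membered ring strain, the C8 facial selectivity, or premature reduction of the allylic acetate could all cause failure. *Fallback:* close the ring at C6–C7 instead. Use an acyclic C6 Z-enal with a (Z)-2-(bromomethyl)alk-2-enoate at C7, cyclise by intramolecular Cr(II) Nozaki–Hiyama allylation, then lactonise. This sets C6/C7 and the α-methylene lactone by a different disconnection.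
2. **Step 17 (NHK union).** Cr(II)/Ni may reduce or ionise the acetoxymethyl butenolide, or fail on the lactol form of 19. *Fallback:* convert 11 to its Z-vinylstannane and join it to the C3 acyl unit (acid chloride or thioester from oxidation of 18) by Stille acyl coupling. This gives the C3 ketone directly and skips the allylic-alcohol oxidation.
3. **Step 9 (RCM).** Forming the α-substituted trisubstituted butenolide next to a vinyl iodide may be sluggish. *Fallback:* make the same γ-stereocentred butenolide from 4-(TBDPSO)-3-iodobut-2-enal (4) by adding lithium ethyl propiolate, then oxidation to the ynone, Noyori Ru-TsDPEN transfer hydrogenation, and Z-selective semireduction with spontaneous lactonisation. The acetoxymethyl group would be installed separately.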